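A small charge of free monomer cannot be spent twice, so before we act on this flask we ask whether its curve has already closed.

in all of them: initiator 0.1 mol%
- south-east: free monomer 0.50 M; protic impurity 0.25 M; temperature 0 °C; the very flask that is asked about, followed so far
- south-west: free monomer 1 M; protic impurity 0.25 M; temperature −15 °C; run made earlier
- flask: free monomer 0.50 M; protic impurity 0.250 M; temperature 0 °C; time 4.0 h

- south-east (time / min: monomer in chains / %, free monomer / %): 50.0: 30.5, 0; 90.0: 30.7, 0.1; 150: 29.7, 0.5; 180: 30.3, 0
- south-west (time / min: monomer in chains / %, free monomer / %): 6.00: 37.6, 13.9; 12.0: 42.7, 5.0; 30.0: 44.1, 0.9; 80.0: 43.8, 0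

(standard deviation of a reading: 0.5 percentage points)

- noon: at 4.0 h add free monomer, 50.0% of the amount charged, then wait 2.0 h
- dawn: change nothing and wait 2.0 h more
- dusk: at 4.0 h take out 90% of the monomer in chains then present, then wait 2.0 h
- autumn: at 4.0 h raise the temperature by 10 K, then wait 2.0 h

- monomer in chains taken out counts as made
- what was read earlier has a scatter of 0.5 percentage points, one standard deviation
- additions bring no volume worth counting

1. monomer in chains, in percent of the free monomer first charged, at 4.0 h
2. which option adds most monomer in chains ("none" when 2 percentage points or less is all one gets) (noon / dawn / dusk / autumn / none)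
3. monomer in chains present, with what was taken out counted in, in percent of the free monomer first charged, after dawn
4. monomer in chains present, with what was taken out counted in, in percent of the free monomer first charged, after dusk

The south-east readings begin after the rise is over, so we draw the rise from the south-west run, at −15 °C and 1 M. In that run monomer in chains climbs at 0.0627 min⁻¹ of the charge over the first 6.00 min, then at 0.00850 min⁻¹ up to 12.0 min, and that drop is the knee. Free monomer in the south-west run reads 5.0% at the knee and 0.9% at 30.0 min, a decay constant of 0.0953 min⁻¹, which gives 7.28 min. This time for the free monomer left past the knee to halve is the tail half-life, a reading that carries the scatter of a small value. Starting from the knee, the south-west free monomer crosses the margin of 2 percentage points at about 21.6 min.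

Taken over to the south-east flask, the asked time of 4.0 h is 33.0 tail half-lives. Its first reading at 50.0 min comes later than the south-west crossing, and its free monomer reads 0% at 180 min. We therefore commit to the mean of its chain readings, 30.3%, and expect dawn, dusk and autumn to gain less than the margin. Noon puts free monomer back, so this reckoning does not reach it. But the south-west decay constant falls from 0.170 min⁻¹ to 0.0953 min⁻¹, which we read, with less confidence, as the chain carriers dying.

The forecast gives 30.3% at the asked time, 30.3% after dawn, 30.3% after dusk and none as the best option, on the ground that “nothing is left to convert”.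

The simulation gives 30.3%, 30.3%, 30.3% and none, and noon loses 11 points.

    free monomer + growing radical → monomer in chains + growing radical, rate k1*[growing radical]*[free monomer] (k = 24000 M⁻¹ s⁻¹, Ea = 13.0 kJ mol⁻¹)
    protic impurity + free monomer → quenched substrate (k = 0.240 M⁻¹ min⁻¹, Ea = 58.0 kJ mol⁻¹)
    free monomer + monomer in chains → side product (k = 0.320 M⁻¹ min⁻¹, Ea = 65.0 kJ mol⁻¹)
    free monomer + initiating radical → growing radical + monomer in chains (k = 9.20 × 10⁵ M⁻¹ s⁻¹, Ea = 20.0 kJ mol⁻¹)
    2 growing radical → dead chain (k = 7.90 × 10⁷ M⁻¹ s⁻¹, Ea = 13.0 kJ mol⁻¹)
    2 free monomer → self-condensation product (k = 0.530 M⁻¹ min⁻¹, Ea = 44.0 kJ mol⁻¹)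
    initiator → 2 initiating radical (k = 0.710 min⁻¹, Ea = 65.0 kJ mol⁻¹)
    (constants at 0 °C)

In this flask free monomer stands at 0.977% at 24.0 min, later than the 21.6 min read for the south-west crossing. By 240 min this limiting reagent is at 0%, beside 76% of the protic impurity. The level itself stands at 30.3% because two growing radicals combine to a dead chain: the same flask without that step reaches 98.0%.

Carried unchanged to the repeat at 25 °C, 7.28 min again makes 4.0 h 33.0 tail half-lives, so we expect that curve closed long before the look. That repeat holds 0% of free monomer and 10.9% in chains.

(The readings come from a simulation with constants of no real substance, and the scatter is random.)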